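A small charge of substrate, 0.034 M in Friday's run, still loses part of itself to the self-condensation product. That product is not read, so it shows as a gap in the balance. The gap opens early, at 3.70% by 0.833 min. Friday's isomer of the product then reads 86.9% at 6.00 min and 86.8% at 12.0 min, while substrate stays at 3.4%, above zero. The late end therefore looks like thermodynamic control, a fixed split of whatever escaped the gap.

| setting | Friday's | Saturday's | flask |
|---|---|---|---|
| substrate | 0.034 M | 0.075 M | 0.050 M |
| remark | run made earlier | run made earlier |  |
| time |  |  | 10 min |

- Friday's (time / min: substrate / %, target / %, isomer of the product / %): 0.833: 26.4, 21.0, 48.9; 2.50: 7.6, 7.8, 81.3; 4.00: 5.4, 5.2, 85.5; 6.00: 3.9, 5.9, 86.9; 10.0: 3.4, 5.3, 86.3; 12.0: 3.3, 5.2, 86.8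
- Saturday's (time / min: substrate / %, target / %, isomer of the product / %): 1.00: 20.5, 16.6, 54.0; 1.50: 12.8, 11.8, 66.6; 2.50: 5.6, 7.4, 77.4; 4.00: 3.7, 4.9, 82.2; 8.00: 4.6, 5.0, 81.4; 12.0: 3.6, 5.3, 80.9

(each reading ± 0.5 percentage points)

- percent here means substrate units held: one self-condensation product counts as two
- steps thought possible: target <-> isomer of the product; substrate <-> target; 2 substrate -> self-condensation product; substrate <-> isomer of the product
- the reaction counts as stopped when no species that holds the substrate changes by six tenths of a point or more over the second half of the time

* why nothing more happens at 10 min, or that something still does (all of the substrate has reacted / forward and back rates have come level / it is still moving)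
* how much of the substrate has reacted by 10 min
* how much target there is at 10 min, in percent of the substrate charged
* how much isomer of the product there is at 10 min, in percent of the substrate charged

The step taking two substrate goes with the square of substrate and the others with its first power, so while the gap stays small, the gap per molar of charge should hold at a given time. Each run gives it independently, at a mean time of 10.0 min:

Friday: gap 5.00%, per molar 1.47 M⁻¹, for this flask 7.35%

Saturday, readings at 8.00 min and 12.0 min averaged: gap 9.60%, per molar 1.28 M⁻¹, for this flask 6.40%

Saturday's charge is twice Friday's, and its gap twice. The two estimates part by 0.95 percentage points, and neither cheats: that is less than the 1.3 points scatter of Friday's stretched figure. Their mean, 1.38 M⁻¹, is the condensation toll, the share of the charge lost per molar of charge.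

The runs' mean split of the remainder then joins the two ends:

isomer share 90.3%, so isomer 84.1%

target share 5.64%, so target 5.25%

substrate share 4.06%, so conversion 96.2%

With substrate above zero and Friday's late readings moving within their scatter, this reckoning takes forward and back rates to have come level in this flask by the asked time. The forecast also says forward and back rates have come level, with conversion 96.4%, target 5.3% and isomer 85%, a little above the isomer reckoned here; its ground: “This means the reversible steps have reached equilibrium.”

The flask gives forward and back rates have come level, conversion 96.3%, target 5.13% and isomer 84.4%.

    target ⇌ isomer of the product (k = 0.0360 s⁻¹)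
    substrate ⇌ target (K = 1.40, k = 0.0330 s⁻¹)
    2 substrate → self-condensation product (k = 0.0400 M⁻¹ s⁻¹)
    substrate ⇌ isomer of the product (K = 23.0, k = 0.00490 s⁻¹)

For the asked flask the toll gives 6.88% of self-condensation product, and that flask holds 6.81% at 10.0 min. The flask charged with 0.20 M reckons to 27.6% of self-condensation product and isomer 65.4%. At 10.0 min it holds 21.7% of self-condensation product, or 1.08 M⁻¹ against the toll's 1.38 M⁻¹. Its remainder still splits with 90.6% as isomer, and that isomer stands at 71.0%.

The earlier runs and the new flask are simulated on assumed constants, and the scatter is random.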